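**Plan**

- Numbering: ring C1 (CH–O-enoate), C2 (C=O), C3 (carries C7H2OH), C4 (=CH), C5 (CH–O-isobutyrate), C6 (CH–iPr). The retrosynthesis cuts, in order, the two silyl ethers, the C1–O acyl bond (4-hydroxytiglate), the C5–O acyl bond (isobutyrate), and then C1–O and C6–C(isopropyl) together.
- Enabling feature: C2 and C5 are para oxygens on a ring whose C3 carries C7. This is a 2-substituted p-benzoquinone masked at C5 as a ketal, in which C6 is β and C1 is α to the C2 carbonyl along the unsubstituted C1–C6 edge.
- Forward order: the only ring is the benzene ring of 1, dearomatised in step 3 and never closed. Step 4 adds isopropyl and the C1 oxygen. C2 is then held as a carbinol while C5 is unmasked, reduced and acylated, after which C2 is re-oxidised. The side-chain acid, made separately by Wittig olefination, is joined last at C1–O.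
- Stereochemistry: C6 from the chiral copper–phosphoramidite catalyst; C1 from dioxirane attack anti to the C6 isopropyl (trans); C5 from hindered-hydride attack anti to isopropyl (C5–O cis to iPr); the E-enoate from a stabilised ylide.

Key step: step 4

Remark 1 (assumption): the (S,R,R) ligand is assigned by carrying over the facial sense it shows with cyclohex-2-enone to the C1=C6 enone of 4. If the dienone responds with the opposite sense, the (R,S,S) ligand is used and nothing else changes.

Remark 2: the C2 carbinol formed in step 5 is carried as its epimer mixture (SMILES left open at C2), because step 10 removes this centre.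

Abbreviations: TBDPS = tert-butyldiphenylsilyl, TES = triethylsilyl, TBS = tert-butyldimethylsilyl. Compounds 6–17 and 22 are described with the ring numbering given above.

**Route**

Step 1
Reactants: 1 2-hydroxy-5-methoxybenzaldehyde
Product: 2 2-(hydroxymethyl)-4-methoxyphenol
Conditions: NaBH4, MeOH, 0 °C
Reagents that add atoms: none
Why: Borohydride reduction of the aryl aldehyde is fast and leaves the phenol and the aryl methyl ether untouched.

Step 2
Reactants: 2 2-(hydroxymethyl)-4-methoxyphenol
Product: 3 2-{[tert-butyl(diphenyl)silyl]oxymethyl}-4-methoxyphenol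
Conditions: TBDPSCl (1.05 equiv), imidazole, CH2Cl2, 0 °C
Reagents that add atoms: tert-butyl(chloro)diphenylsilane, CC(C)(C)[Si](Cl)(c1ccccc1)c1ccccc1
Why: Chemoselective silylation; under imidazole catalysis the primary benzylic alcohol is much more nucleophilic towards the hindered chlorosilane than the hydrogen-bonded phenol, so one equivalent should give the alkyl silyl ether.

Step 3
Reactants: 3 2-{[tert-butyl(diphenyl)silyl]oxymethyl}-4-methoxyphenol
Product: 4 2-{[tert-butyl(diphenyl)silyl]oxymethyl}-4,4-dimethoxycyclohexa-2,5-dien-1-one (C2 carbonyl, C5 dimethyl ketal, C3 carries C7)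
Conditions: PhI(OAc)2, MeOH/CH2Cl2, 0 °C; NaHCO3
Reagents that add atoms: methanol, CO
Why: Oxidative dearomatisation of a p-methoxyphenol with the trivalent iodine reagent; methanol captures the oxidised ring at the methoxy-bearing carbon C5 and gives the quinone monoketal.

Step 4
Reactants: 4 2-{[tert-butyl(diphenyl)silyl]oxymethyl}-4,4-dimethoxycyclohexa-2,5-dien-1-one; 5 diisopropylzinc
Product: 9 (5R,6R)-2-{[tert-butyl(diphenyl)silyl]oxymethyl}-6-hydroxy-4,4-dimethoxy-5-(propan-2-yl)cyclohex-2-en-1-one, via isopropylzinc dienolate 6 (not isolated), via trimethylsilyl dienol ether 7 (not isolated), via silyloxy epoxide 8 (not isolated)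
Conditions: Cu(OTf)2 (2 mol %), O,O′-[(S)-1,1′-binaphthalene-2,2′-diyl] N,N-bis[(R)-1-phenylethyl]phosphoramidite (4 mol %), iPr2Zn, toluene, −30 °C; TMSOTf, −30 °C, then Et3N, pentane, cold aq. NaHCO3 wash; crude 7, dimethyldioxirane (acetone solution, from acetone and KHSO5), CH2Cl2, −78 to −40 °C; aq. citric acid, THF, 0 °C
Reagents that add atoms: diisopropylzinc (5), CC(C)[Zn]C(C)C; dimethyldioxirane, CC1(C)OO1 (the C1 oxygen); trimethylsilyl trifluoromethanesulfonate, C[Si](C)(C)OS(=O)(=O)C(F)(F)F (silyl group held only by 7 and 8)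
Why: The dialkylzinc reduces the Cu(OTf)2/phosphoramidite precatalyst to a monovalent copper complex, which transfers isopropyl to C6 through a π-complex and a trivalent copper intermediate to give zinc dienolate 6; O-silylation fixes this as the cross-conjugated 2-silyloxydiene 7, the dioxirane epoxidises its electron-rich C1=C2 bond, and mild acid opens silyloxyoxirane 8 to the C1 carbinol beside the restored C2 ketone. The closest known reaction types are the copper–phosphoramidite addition of dialkylzincs to quinone monoketals, the silyl triflate trapping of the resulting zinc enolates and the Rubottom α′-hydroxylation of enone-derived silyl dienol ethers, run here in sequence without purifying 6–8. No ring is closed; the step forms only C6–C(isopropyl) and C1–O. C6 is set by the ligand, which selects the enone face at C6, and C1 by the substrate, since the dioxirane approaches C1=C2 on the face opposite the adjacent isopropyl group, so C1–O and C6–isopropyl should be trans. Addition must occur at C6 and not C4, which the C3 substituent secures because α-substituted enones are much poorer acceptors in this catalysis, and oxidation must occur at C1=C2 and not C3=C4, which the silyloxy donor secures. The ketal should survive because the enolate consumes the silyl triflate at low temperature and the excess is quenched with amine before warming.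

Step 5
Reactants: 9 (5R,6R)-2-{[tert-butyl(diphenyl)silyl]oxymethyl}-6-hydroxy-4,4-dimethoxy-5-(propan-2-yl)cyclohex-2-en-1-one
Product: 11 C5-ketone diol: ring C1H(OH)–C2H(OH)–C3(CH2OTBDPS)=C4H–C5(=O)–C6H(iPr); C1 and C6 as in 23; C2 epimers, via diol ketal 10 (not isolated)
Conditions: NaBH4, CeCl3·7H2O, MeOH, −78 °C; acetone quench; then 0.5 M aq. HCl, THF, 0 °C
Reagents that add atoms: water, O
Why: Luche 1,2-reduction turns the C2 ketone into an allylic carbinol, after which the C5 dimethyl ketal is an ordinary allylic ketal that dilute acid hydrolyses through an allyl-stabilised oxocarbenium ion; reducing C2 first avoids the ene-1,4-dione, which would tautomerise to a hydroquinone.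

Step 6
Reactants: 11 C5-ketone diol
Product: 12 bis(triethylsilyl) ether of 11: C1–OTES, C2–OTES, C5 ketone, C7–OTBDPS; C1 and C6 as in 23
Conditions: TESOTf, 2,6-lutidine, CH2Cl2, −78 °C
Reagents that add atoms: triethylsilyl trifluoromethanesulfonate, CC[Si](CC)(CC)OS(=O)(=O)C(F)(F)F
Why: Silyl triflate/2,6-lutidine silylation caps both secondary alcohols, including the hindered C1–OH, and removes the β-hydroxy ketone that could dehydrate.

Step 7
Reactants: 12 bis(triethylsilyl) ether, C5 ketone
Product: 13 C5 alcohol: C1–OTES, C2–OTES, C5–OH cis to the C6 isopropyl (5S), C7–OTBDPS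
Conditions: LiBH(s-Bu)3 (L-Selectride), THF, −78 °C; then H2O
Reagents that add atoms: none
Why: 1,2-Reduction with a hindered trialkylborohydride; hydride should reach the C5 carbonyl from the face opposite the adjacent C6 isopropyl (equatorial delivery), and conjugate reduction is disfavoured because the β-carbon C3 is fully substituted, so C5–OH forms cis to isopropyl.

Step 8
Reactants: 13 C5 alcohol; 14 isobutyryl chloride (2-methylpropanoyl chloride)
Product: 15 C5 isobutyrate: C1–OTES, C2–OTES, C5–OC(O)iPr, C7–OTBDPS; C1, C5, C6 as in 23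
Conditions: pyridine, DMAP (cat.), CH2Cl2, 0 °C
Reagents that add atoms: isobutyryl chloride (14), CC(C)C(Cl)=O
Why: DMAP-catalysed acylation of the only free hydroxyl; the C5–O bond is not touched, so the configuration is retained.

Step 9
Reactants: 15 C5 isobutyrate, bis(triethylsilyl) ether
Product: 16 C1,C2-diol: C1–OH, C2–OH (epimers), C5 isobutyrate, C7–OTBDPS
Conditions: pyridinium p-toluenesulfonate (cat.), MeOH/CH2Cl2, 0 °C to rt
Reagents that add atoms: none
Why: Acid-catalysed methanolysis cleaves the two triethylsilyl ethers much faster than the primary tert-butyldiphenylsilyl ether, and the isobutyrate is inert; it cannot migrate to C1–OH because the two oxygens are trans-1,3.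

Step 10
Reactants: 16 C1,C2-diol
Product: 17 α-hydroxy enone: C1–OH, C2 ketone, C3(CH2OTBDPS)=C4, C5 isobutyrate, C6 isopropyl; C1, C5, C6 as in 23
Conditions: MnO2 (activated, excess), CH2Cl2, rt
Reagents that add atoms: none
Why: Chemoselective allylic oxidation; MnO2 oxidises the allylic C2 carbinol of either epimer to the enone and leaves the saturated C1 carbinol.

Step 11
Reactants: 18 (tert-butyldimethylsilyloxy)acetaldehyde; 19 ethyl 2-(triphenylphosphoranylidene)propanoate
Product: 20 ethyl (E)-4-(tert-butyldimethylsilyloxy)-2-methylbut-2-enoate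
Conditions: CH2Cl2, rt
Reagents that add atoms: ethyl 2-(triphenylphosphoranylidene)propanoate (19), CCOC(=O)C(C)=P(c1ccccc1)(c1ccccc1)c1ccccc1
Why: Wittig olefination with a stabilised α-methyl ylide should give the (E)-trisubstituted enoate.

Step 12
Reactants: 20 ethyl (E)-4-(tert-butyldimethylsilyloxy)-2-methylbut-2-enoate
Product: 21 (E)-4-(tert-butyldimethylsilyloxy)-2-methylbut-2-enoic acid
Conditions: LiOH, THF/H2O, rt; then 1 M HCl to pH 4
Reagents that add atoms: lithium hydroxide, [Li+].[OH-] (the carboxyl OH oxygen)
Why: Saponification of the ethyl ester; the primary TBS ether is stable to aqueous hydroxide and the alkene geometry is unaffected.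

Step 13
Reactants: 17 α-hydroxy enone; 21 (E)-4-(tert-butyldimethylsilyloxy)-2-methylbut-2-enoic acid
Product: 22 bis-silyl ether of the target: C1–O-[(E)-4-(TBSO)-2-methylbut-2-enoyl], C2 ketone, C5 isobutyrate, C7–OTBDPS
Conditions: EDC·HCl, DMAP (0.3 equiv), CH2Cl2, 0 °C to rt
Reagents that add atoms: (E)-4-(tert-butyldimethylsilyloxy)-2-methylbut-2-enoic acid (21), C/C(=C\CO[Si](C)(C)C(C)(C)C)C(=O)O
Why: Steglich esterification of the only free hydroxyl; the C1–O bond is retained, and the E-enoate is the more stable geometry, so the acyl-pyridinium intermediate should not erode it.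

Step 14
Reactants: 22 bis-silyl ether of the target
Product: 23 (1R,5S,6S)-3-(hydroxymethyl)-5-[(2-methylpropanoyl)oxy]-2-oxo-6-(propan-2-yl)cyclohex-3-en-1-yl (2E)-4-hydroxy-2-methylbut-2-enoate
Conditions: HF·pyridine, pyridine, THF, 0 °C to rt
Reagents that add atoms: none
Why: Fluoride-mediated desilylation under buffered, mildly acidic conditions should remove both primary silyl ethers without the base that could cause acyl migration, epimerisation at C1 or elimination.

**Compound list**

1 | 2-hydroxy-5-methoxybenzaldehyde | COc1ccc(O)c(C=O)c1 | starting material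
2 | 2-(hydroxymethyl)-4-methoxyphenol | COc1ccc(O)c(CO)c1 | intermediate
3 | 2-{[tert-butyl(diphenyl)silyl]oxymethyl}-4-methoxyphenol | COc1ccc(O)c(CO[Si](c2ccccc2)(c2ccccc2)C(C)(C)C)c1 | intermediate
4 | 2-{[tert-butyl(diphenyl)silyl]oxymethyl}-4,4-dimethoxycyclohexa-2,5-dien-1-one | O=C1C=CC(OC)(OC)C=C1CO[Si](c1ccccc1)(c1ccccc1)C(C)(C)C | intermediate
5 | diisopropylzinc | CC(C)[Zn]C(C)C | starting material
6 | isopropylzinc dienolate (O–Zn at C2, C1=C2 and C3=C4, isopropyl at C6) | CC(C)[Zn]OC1=C[C@@H](C(C)C)C(OC)(OC)C=C1CO[Si](c1ccccc1)(c1ccccc1)C(C)(C)C | intermediate (not isolated)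
7 | trimethylsilyl dienol ether (2-silyloxydiene, C1=C2 and C3=C4) | C[Si](C)(C)OC1=C[C@@H](C(C)C)C(OC)(OC)C=C1CO[Si](c1ccccc1)(c1ccccc1)C(C)(C)C | intermediate (not isolated)
8 | C1–C2 silyloxy epoxide (oxirane oxygen anti to the C6 isopropyl) | C[Si](C)(C)O[C@@]12O[C@@H]1[C@@H](C(C)C)C(OC)(OC)C=C2CO[Si](c1ccccc1)(c1ccccc1)C(C)(C)C | intermediate (not isolated)
9 | (5R,6R)-2-{[tert-butyl(diphenyl)silyl]oxymethyl}-6-hydroxy-4,4-dimethoxy-5-(propan-2-yl)cyclohex-2-en-1-one | O[C@H]1C(=O)C(CO[Si](c2ccccc2)(c2ccccc2)C(C)(C)C)=CC(OC)(OC)[C@@H]1C(C)C | intermediate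
10 | diol ketal (C1–OH, C2–OH epimers, C5 dimethyl ketal) | O[C@H]1C(O)C(CO[Si](c2ccccc2)(c2ccccc2)C(C)(C)C)=CC(OC)(OC)[C@@H]1C(C)C | intermediate (not isolated)
11 | C5-ketone diol (C1–OH, C2–OH epimers, C3=C4–C5=O) | O[C@H]1C(O)C(CO[Si](c2ccccc2)(c2ccccc2)C(C)(C)C)=CC(=O)[C@@H]1C(C)C | intermediate
12 | bis(triethylsilyl) ether of 11 | CC[Si](CC)(CC)O[C@H]1C(O[Si](CC)(CC)CC)C(CO[Si](c2ccccc2)(c2ccccc2)C(C)(C)C)=CC(=O)[C@@H]1C(C)C | intermediate
13 | C5 alcohol, C5–OH cis to isopropyl (5S) | CC[Si](CC)(CC)O[C@H]1C(O[Si](CC)(CC)CC)C(CO[Si](c2ccccc2)(c2ccccc2)C(C)(C)C)=C[C@H](O)[C@@H]1C(C)C | intermediate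
14 | isobutyryl chloride | CC(C)C(Cl)=O | starting material
15 | C5 isobutyrate, C1/C2 bis(triethylsilyl) ether | CC[Si](CC)(CC)O[C@H]1C(O[Si](CC)(CC)CC)C(CO[Si](c2ccccc2)(c2ccccc2)C(C)(C)C)=C[C@H](OC(=O)C(C)C)[C@@H]1C(C)C | intermediate
16 | C1,C2-diol, C5 isobutyrate | O[C@H]1C(O)C(CO[Si](c2ccccc2)(c2ccccc2)C(C)(C)C)=C[C@H](OC(=O)C(C)C)[C@@H]1C(C)C | intermediate
17 | α-hydroxy enone (C1–OH, C2=O), C5 isobutyrate, C7–OTBDPS | O[C@H]1C(=O)C(CO[Si](c2ccccc2)(c2ccccc2)C(C)(C)C)=C[C@H](OC(=O)C(C)C)[C@@H]1C(C)C | intermediate
18 | (tert-butyldimethylsilyloxy)acetaldehyde | O=CCO[Si](C)(C)C(C)(C)C | starting material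
19 | ethyl 2-(triphenylphosphoranylidene)propanoate | CCOC(=O)C(C)=P(c1ccccc1)(c1ccccc1)c1ccccc1 | starting material
20 | ethyl (E)-4-(tert-butyldimethylsilyloxy)-2-methylbut-2-enoate | CCOC(=O)/C(C)=C/CO[Si](C)(C)C(C)(C)C | intermediate
21 | (E)-4-(tert-butyldimethylsilyloxy)-2-methylbut-2-enoic acid | C/C(=C\CO[Si](C)(C)C(C)(C)C)C(=O)O | intermediate
22 | bis-silyl ether of the target (side-chain OTBS, C7–OTBDPS) | C/C(=C\CO[Si](C)(C)C(C)(C)C)C(=O)O[C@H]1C(=O)C(CO[Si](c2ccccc2)(c2ccccc2)C(C)(C)C)=C[C@H](OC(=O)C(C)C)[C@@H]1C(C)C | intermediate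
23 | (1R,5S,6S)-3-(hydroxymethyl)-5-[(2-methylpropanoyl)oxy]-2-oxo-6-(propan-2-yl)cyclohex-3-en-1-yl (2E)-4-hydroxy-2-methylbut-2-enoate | C/C(=C\CO)C(=O)O[C@H]1C(=O)C(CO)=C[C@H](OC(=O)C(C)C)[C@@H]1C(C)C | target

**Step count**

Total: 14 steps. Longest linear sequence: 12 steps (steps 1–10, 13, 14); steps 11–12 make the side-chain acid.

**Steps most likely to fail, with fallbacks**

Step 4. The silyl triflate may ionise the allylic ketal of the silyl dienol ether and lead to aromatisation. Silylation of the sluggish zinc enolate may be incomplete. A radical background addition of the secondary alkylzinc may lower the enantiomeric purity. Fallback, from 4 back to 9: the copper-catalysed addition is run alone and quenched with aqueous NH4Cl, and the ketone (5S)-2-{[tert-butyl(diphenyl)silyl]oxymethyl}-4,4-dimethoxy-5-(propan-2-yl)cyclohex-2-en-1-one F1 is isolated. C1 is its only enolisable position because C5 is quaternary, so KN(SiMe3)2 in THF at −78 °C should give the C1 enolate cleanly. Oxidation of this enolate with 2-(phenylsulfonyl)-3-phenyloxaziridine, again anti to the isopropyl group, should deliver 9. This replaces the silyl triflate and the dioxirane by a base-mediated enolate hydroxylation.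

Step 7. Hydride delivery may occur on the wrong face of the C5 carbonyl if the ring adopts the conformer with axial isopropyl and axial C1–OTES, giving C5–OH trans to isopropyl. Fallback, from 12 back to 15: the ketone is reduced with NaBH4/CeCl3 in MeOH, where axial delivery by the small hydride should favour the C5-epimeric alcohol F2 (C5–OH trans to isopropyl). A Mitsunobu reaction of this alcohol with isobutyric acid (PPh3, diisopropyl azodicarboxylate, toluene) inverts C5 and installs the ester in one operation, arriving at 15. Allylic transposition is unlikely because C3 is fully substituted.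

Step 13. Acylation of the hindered C1 ketol by the α-branched, conjugated acid may be slow, so that N-acylurea formation or base-induced epimerisation at C1 competes. Fallback, from 17 back to 22: 17 is acylated with the more reactive 2-(diethoxyphosphoryl)propanoic acid (EDC·HCl, DMAP) to give the C1 2-(diethoxyphosphoryl)propanoate F3. A Horner–Wadsworth–Emmons reaction of this phosphonate with aldehyde 18 under LiCl/iPr2NEt in MeCN should then build the (E)-enoate on the substrate and give 22.

**Further compounds**

F1 | step 4 | (5S)-2-{[tert-butyl(diphenyl)silyl]oxymethyl}-4,4-dimethoxy-5-(propan-2-yl)cyclohex-2-en-1-one | O=C1C[C@@H](C(C)C)C(OC)(OC)C=C1CO[Si](c1ccccc1)(c1ccccc1)C(C)(C)C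
F2 | step 7 | C5-epimeric alcohol (C5–OH trans to isopropyl), C1/C2 bis(triethylsilyl) ether, C7–OTBDPS | CC[Si](CC)(CC)O[C@H]1C(O[Si](CC)(CC)CC)C(CO[Si](c2ccccc2)(c2ccccc2)C(C)(C)C)=C[C@@H](O)[C@@H]1C(C)C
F3 | step 13 | C1 2-(diethoxyphosphoryl)propanoate of 17 (phosphonate α-carbon as epimer mixture) | CCOP(=O)(OCC)C(C)C(=O)O[C@H]1C(=O)C(CO[Si](c2ccccc2)(c2ccccc2)C(C)(C)C)=C[C@H](OC(=O)C(C)C)[C@@H]1C(C)C
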